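## Retrosynthetic overview

1. Target 11 ⇐ triol 10 by lipase acetylation of the primary hydroxyl; 10 ⇐ enone 9 by Morita–Baylis–Hillman hydroxymethylation with formaldehyde at C3.
2. 9 ⇐ epoxy ketone monoketal 7 by i-Bu2AlH reduction on the epoxide face, then ketal hydrolysis to unveil the enone.
3. 7 ⇐ racemic quinone monoketal carbinol 6 by the key C–O bond-forming step: an alkoxide-directed, tartrate-mediated nucleophilic epoxidation run as a kinetic resolution, which fixes the carbinol centre and both oxirane carbons.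
4. 6 ⇐ phenol 5 (PhI(OAc)2/MeOH dearomatisation) ⇐ 2-bromo-4-methoxyphenol 3 (dilithiation) + (2E,6E)-farnesal 2 (from farnesol 1).
5. Ring order: the six-membered carbocycle comes from the purchased arene; the only ring formed is the oxirane (step 4).

Assumption: D-(–)-diisopropyl tartrate is taken as the tartrate enantiomer that makes (S)-6 the fast-reacting enantiomer in step 4; if the sense proves opposite, L-(+)-diisopropyl tartrate is used and nothing else changes.

## Route

Step 1
Reactants: 1 (2E,6E)-farnesol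
Product: 2 (2E,6E)-farnesal
Conditions: MnO2 (15 equiv), CH2Cl2, rt, 2 h
Reagents that add atoms: none
Why: Allylic alcohol oxidation with activated MnO2 stops at the enal and leaves the 2E geometry and the remote trisubstituted alkenes untouched.

Step 2
Reactants: 3 2-bromo-4-methoxyphenol; 2 (2E,6E)-farnesal
Product: 5 rac-2-[(2E,6E)-1-hydroxy-3,7,11-trimethyldodeca-2,6,10-trien-1-yl]-4-methoxyphenol, via lithium 2-lithio-4-methoxyphenolate 4 (not isolated)
Conditions: 3 (1.2 equiv), n-BuLi (2.4 equiv), Et2O, 0 °C → rt; then 2, THF, –78 °C; aq. NH4Cl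
Reagents that add atoms: none
Why: Deprotonation then bromine–lithium exchange gives the ortho-lithiated phenoxide, which adds 1,2 to the enal (aryllithium carbonyl addition) to give the racemic carbinol, whose configuration is settled later by the resolution in step 4.

Step 3
Reactants: 5 rac-2-[(2E,6E)-1-hydroxy-3,7,11-trimethyldodeca-2,6,10-trien-1-yl]-4-methoxyphenol
Product: 6 rac-2-[(2E,6E)-1-hydroxy-3,7,11-trimethyldodeca-2,6,10-trien-1-yl]-4,4-dimethoxycyclohexa-2,5-dien-1-one
Conditions: PhI(OAc)2 (1.1 equiv), MeOH, 0 °C, 20 min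
Reagents that add atoms: methanol (CO)
Why: Hypervalent-iodine oxidative dearomatisation of a para-methoxyphenol in methanol traps the phenoxonium ion at the methoxy-bearing carbon, giving the para-quinone monoketal with the ketone next to the carbinol-bearing carbon, fast enough at 0 °C for the acid-labile ortho-hydroxybenzylic allylic alcohol (used crude) to survive.

Step 4
Reactants: 6 rac-2-[(2E,6E)-1-hydroxy-3,7,11-trimethyldodeca-2,6,10-trien-1-yl]-4,4-dimethoxycyclohexa-2,5-dien-1-one
Product: 7 (1S,6R)-1-[(1S,2E,6E)-1-hydroxy-3,7,11-trimethyldodeca-2,6,10-trien-1-yl]-5,5-dimethoxy-7-oxabicyclo[4.1.0]hept-3-en-2-one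
Conditions: Ph3COOH (0.55 equiv), NaN(SiMe3)2 (2.5 equiv), D-(–)-DIPT (1.2 equiv), 4 Å MS, PhMe, –65 °C, to ca. 50% conversion; aq. NH4Cl; unreacted (R)-6 removed by chromatography
Reagents that add atoms: trityl hydroperoxide (OOC(c1ccccc1)(c1ccccc1)c1ccccc1)
Why: Proposed new method: a tartrate-mediated, alkoxide-directed nucleophilic epoxidation run as a kinetic resolution of a racemic secondary carbinol, in which the sodium alkoxide of 6, sodium diisopropyl tartrate and Ph3COONa form a mixed aggregate that delivers the peroxide oxygen to the dienone β-carbon on the ring face syn to the C1′–O–Na and the resulting enolate closes the second C–O bond; allylic strain holds C1′–H in the ring plane toward the C=O, so the alkoxide sits on one face and the farnesyl-derived chain on the other, which fixes the relative configuration of C1′ and the oxirane, while the chiral tartrate makes delivery fast to one ring face only, so only (S)-6 is epoxidised and all three stereocentres of 7 are set in one step; the closest known reactions are the tartrate-mediated nucleophilic epoxidation of 2-(hydroxymethyl)quinone monoketals (primary carbinols, no resolution) and the Sharpless kinetic resolution of secondary allylic alcohols (electrophilic, electron-rich alkenes only).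

Step 5
Reactants: 7 (1S,6R)-1-[(1S,2E,6E)-1-hydroxy-3,7,11-trimethyldodeca-2,6,10-trien-1-yl]-5,5-dimethoxy-7-oxabicyclo[4.1.0]hept-3-en-2-one
Product: 9 (1R,5S,6S)-5-hydroxy-6-[(1S,2E,6E)-1-hydroxy-3,7,11-trimethyldodeca-2,6,10-trien-1-yl]-7-oxabicyclo[4.1.0]hept-3-en-2-one, via diol ketal 8 (not isolated)
Conditions: i-Bu2AlH (3 equiv), THF, –78 °C; then 10% aq. oxalic acid, 0 °C → rt
Reagents that add atoms: water (O)
Why: In this anti-selective α,β-epoxy ketone reduction the C1′–O–Al(i-Bu)2 group on the quaternary carbon blocks the face opposite the oxirane and the oxirane oxygen coordinates aluminium, so hydride enters syn to the epoxide oxygen and sets the ring carbinol (5S in 9) trans to the epoxide, after which mild acid hydrolyses the allylic dimethyl ketal to the enone (ketal hydrolysis).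

Step 6
Reactants: 9 (1R,5S,6S)-5-hydroxy-6-[(1S,2E,6E)-1-hydroxy-3,7,11-trimethyldodeca-2,6,10-trien-1-yl]-7-oxabicyclo[4.1.0]hept-3-en-2-one
Product: 10 (1R,5S,6R)-5-hydroxy-3-(hydroxymethyl)-6-[(1S,2E,6E)-1-hydroxy-3,7,11-trimethyldodeca-2,6,10-trien-1-yl]-7-oxabicyclo[4.1.0]hept-3-en-2-one
Conditions: 37% aq. CH2O (3 equiv), 4-(dimethylamino)pyridine (0.3 equiv), THF/H2O 1:1, rt
Reagents that add atoms: formaldehyde (C=O)
Why: In this Morita–Baylis–Hillman reaction the amine adds reversibly to the enone β-carbon, the enolate captures formaldehyde at the α-carbon and the amine is eliminated, installing CH2OH at C3 without touching any stereocentre.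

Step 7
Reactants: 10 (1R,5S,6R)-5-hydroxy-3-(hydroxymethyl)-6-[(1S,2E,6E)-1-hydroxy-3,7,11-trimethyldodeca-2,6,10-trien-1-yl]-7-oxabicyclo[4.1.0]hept-3-en-2-one
Product: 11 [(1R,5S,6R)-5-hydroxy-6-[(1S,2E,6E)-1-hydroxy-3,7,11-trimethyldodeca-2,6,10-trien-1-yl]-2-oxo-7-oxabicyclo[4.1.0]hept-3-en-3-yl]methyl acetate (CNP0137670.2)
Conditions: vinyl acetate (5 equiv), immobilised Candida antarctica lipase B, MTBE, 30 °C
Reagents that add atoms: vinyl acetate (CC(=O)OC=C)
Why: Regioselective lipase-catalysed transesterification acylates only the unhindered primary allylic hydroxyl under neutral conditions, because the two secondary hydroxyls flanking the quaternary oxirane carbon are too hindered for the enzyme.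

## Compound list

The descriptor at the quaternary oxirane carbon changes between 7/8/9 and 10/11 only because CIP priorities change; its geometry is the same throughout.

1 | (2E,6E)-farnesol | OC/C=C(\C)CC/C=C(\C)CCC=C(C)C | starting material
2 | (2E,6E)-farnesal | O=C/C=C(\C)CC/C=C(\C)CCC=C(C)C | intermediate
3 | 2-bromo-4-methoxyphenol | COc1ccc(O)c(Br)c1 | starting material
4 | lithium 2-lithio-4-methoxyphenolate | COc1ccc(O[Li])c([Li])c1 | intermediate
5 | rac-2-[(2E,6E)-1-hydroxy-3,7,11-trimethyldodeca-2,6,10-trien-1-yl]-4-methoxyphenol (racemic at the carbinol carbon) | COc1ccc(O)c(c1)C(O)/C=C(\C)CC/C=C(\C)CCC=C(C)C | intermediate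
6 | rac-2-[(2E,6E)-1-hydroxy-3,7,11-trimethyldodeca-2,6,10-trien-1-yl]-4,4-dimethoxycyclohexa-2,5-dien-1-one (racemic at the carbinol carbon) | COC1(OC)C=CC(=O)C(=C1)C(O)/C=C(\C)CC/C=C(\C)CCC=C(C)C | intermediate
7 | (1S,6R)-1-[(1S,2E,6E)-1-hydroxy-3,7,11-trimethyldodeca-2,6,10-trien-1-yl]-5,5-dimethoxy-7-oxabicyclo[4.1.0]hept-3-en-2-one | C1=CC(=O)[C@@]2([C@@H](O)/C=C(\C)CC/C=C(\C)CCC=C(C)C)O[C@H]2C1(OC)OC | intermediate
8 | (1S,2S,6R)-1-[(1S,2E,6E)-1-hydroxy-3,7,11-trimethyldodeca-2,6,10-trien-1-yl]-5,5-dimethoxy-7-oxabicyclo[4.1.0]hept-3-en-2-ol | C1=C[C@H](O)[C@@]2([C@@H](O)/C=C(\C)CC/C=C(\C)CCC=C(C)C)O[C@H]2C1(OC)OC | intermediate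
9 | (1R,5S,6S)-5-hydroxy-6-[(1S,2E,6E)-1-hydroxy-3,7,11-trimethyldodeca-2,6,10-trien-1-yl]-7-oxabicyclo[4.1.0]hept-3-en-2-one | C1=C[C@H](O)[C@@]2([C@@H](O)/C=C(\C)CC/C=C(\C)CCC=C(C)C)O[C@H]2C1=O | intermediate
10 | (1R,5S,6R)-5-hydroxy-3-(hydroxymethyl)-6-[(1S,2E,6E)-1-hydroxy-3,7,11-trimethyldodeca-2,6,10-trien-1-yl]-7-oxabicyclo[4.1.0]hept-3-en-2-one | OCC1=C[C@H](O)[C@@]2([C@@H](O)/C=C(\C)CC/C=C(\C)CCC=C(C)C)O[C@H]2C1=O | intermediate
11 | [(1R,5S,6R)-5-hydroxy-6-[(1S,2E,6E)-1-hydroxy-3,7,11-trimethyldodeca-2,6,10-trien-1-yl]-2-oxo-7-oxabicyclo[4.1.0]hept-3-en-3-yl]methyl acetate | CC(=O)OCC1=C[C@H](O)[C@@]2([C@@H](O)/C=C(\C)CC/C=C(\C)CCC=C(C)C)O[C@H]2C1=O | target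

## Step count and risks

Total step count: 7. Longest linear sequence: 7 (1 → 2 → 5 → 6 → 7 → 9 → 10 → 11).

**Step 4 (the proposed new resolution–epoxidation).** The risks are a low selectivity factor with a secondary alkoxide, competing undirected epoxidation of the unsubstituted enone alkene, and the unverified sense of tartrate control. The fallback uses known chemistry and sets out from 6. A Sharpless kinetic resolution (Ti(OiPr)4, L-(+)-DIPT, t-BuOOH, 4 Å MS, CH2Cl2, –20 °C, about 55–60% conversion) acts on the electron-rich 2′,3′-alkene of the side chain. It consumes the (R)-enantiomer as 2-[(S)-hydroxy{(2R,3R)-3-[(3E)-4,8-dimethylnona-3,7-dien-1-yl]-3-methyloxiran-2-yl}methyl]-4,4-dimethoxycyclohexa-2,5-dien-1-one F2, which is discarded. It leaves 2-[(1S,2E,6E)-1-hydroxy-3,7,11-trimethyldodeca-2,6,10-trien-1-yl]-4,4-dimethoxycyclohexa-2,5-dien-1-one F1 in high ee. F1 is then epoxidised by the achiral alkoxide-directed nucleophilic epoxidation (Ph3COOH, NaN(SiMe3)2, PhMe, –65 °C, no tartrate), relying only on the allylic-strain control described in step 4. The route is rejoined at 7.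

**Step 5 (facial selectivity of the ketone reduction and survival of the epoxy alcohol in the acidic hydrolysis).** If the wrong ring-carbinol epimer dominates or the telescoped hydrolysis is not clean, the fallback sets out from 7. The ketal is hydrolysed first (wet CF3CO2H, CH2Cl2, 0 °C) to the epoxyquinone (1S,6R)-1-[(1S,2E,6E)-1-hydroxy-3,7,11-trimethyldodeca-2,6,10-trien-1-yl]-7-oxabicyclo[4.1.0]hept-3-ene-2,5-dione F3. A hydroxyl-directed reduction with Me4NBH(OAc)3 (MeCN/AcOH, –30 °C) follows. The alkoxyborohydride formed at the side-chain hydroxyl reduces only the β-hydroxy ketone, by internal delivery through a chair transition state with the alkenyl group equatorial, on the epoxide face. The route is rejoined at 9.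

**Step 6 (Morita–Baylis–Hillman reaction on a base-sensitive γ-hydroxy epoxy enone).** The risks are sluggish amine addition next to the carbinol and base-induced isomerisation or aromatisation. The fallback sets out from 9. α-Iodination (I2, pyridine, CH2Cl2, 0 °C) gives (1R,5S,6R)-5-hydroxy-6-[(1S,2E,6E)-1-hydroxy-3,7,11-trimethyldodeca-2,6,10-trien-1-yl]-3-iodo-7-oxabicyclo[4.1.0]hept-3-en-2-one F4. A Stille coupling with Bu3SnCH2OH (Pd(PPh3)4, CuI, THF, 50 °C) then installs the hydroxymethyl group. The route is rejoined at 10.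

Further compounds
F1 | step 4 | 2-[(1S,2E,6E)-1-hydroxy-3,7,11-trimethyldodeca-2,6,10-trien-1-yl]-4,4-dimethoxycyclohexa-2,5-dien-1-one | COC1(OC)C=CC(=O)C(=C1)[C@@H](O)/C=C(\C)CC/C=C(\C)CCC=C(C)C
F2 | step 4 | 2-[(S)-hydroxy{(2R,3R)-3-[(3E)-4,8-dimethylnona-3,7-dien-1-yl]-3-methyloxiran-2-yl}methyl]-4,4-dimethoxycyclohexa-2,5-dien-1-one | COC1(OC)C=CC(=O)C(=C1)[C@H](O)[C@H]2O[C@]2(C)CC/C=C(\C)CCC=C(C)C
F3 | step 5 | (1S,6R)-1-[(1S,2E,6E)-1-hydroxy-3,7,11-trimethyldodeca-2,6,10-trien-1-yl]-7-oxabicyclo[4.1.0]hept-3-ene-2,5-dione | C1=CC(=O)[C@@]2([C@@H](O)/C=C(\C)CC/C=C(\C)CCC=C(C)C)O[C@H]2C1=O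
F4 | step 6 | (1R,5S,6R)-5-hydroxy-6-[(1S,2E,6E)-1-hydroxy-3,7,11-trimethyldodeca-2,6,10-trien-1-yl]-3-iodo-7-oxabicyclo[4.1.0]hept-3-en-2-one | IC1=C[C@H](O)[C@@]2([C@@H](O)/C=C(\C)CC/C=C(\C)CCC=C(C)C)O[C@H]2C1=O
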